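in all of them: L 0.10 M
- dawn: X 0.76 equiv; run made earlier
- summer: X 1.5 equiv; run made earlier
- dusk: X 1.8 equiv; run made earlier
- north: X 0.950 equiv; time 8.0 h
- west: X 1.40 equiv; time 8.0 h
- north-west: X 2.10 equiv; time 8.0 h

| run | time / h | L / % | G / % | D / % | J / % |
|---|---|---|---|---|---|
| dawn | 0.667 | 34.5 | 60.5 | 5.3 | 2.9 |
| dawn | 1.33 | 30.6 | 60.4 | 3.8 | 5.4 |
| dawn | 2.50 | 31.4 | 60.2 | 2.5 | 4.9 |
| dawn | 4.00 | 30.5 | 61.0 | 5.9 | 4.3 |
| dawn | 8.00 | 32.8 | 59.9 | 5.9 | 3.4 |
| summer | 0.667 | 5.0 | 72.5 | 21.5 | 0.6 |
| summer | 1.33 | 2.5 | 67.9 | 28.7 | 2.8 |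
| summer | 2.50 | 0 | 65.1 | 32.6 | 2.5 |
| summer | 4.00 | 1.3 | 63.7 | 33.8 | 1.1 |
| summer | 8.00 | 0 | 61.9 | 33.7 | 1.7 |
| dusk | 0.667 | 2.7 | 67.1 | 28.7 | 3.8 |
| dusk | 2.00 | 0 | 53.2 | 42.6 | 0.7 |
| dusk | 4.00 | 0 | 48.2 | 48.8 | 0.7 |
| dusk | 6.00 | 0 | 47.9 | 53.4 | 0 |
| dusk | 8.00 | 0.1 | 45.3 | 52.2 | 2.1 |

(each reading ± 1 percentage point)



* which of these there is most of at the end, counted by the L in it, north (L / D / J / G)
* which of these there is most of at the end, counted by the L in it, west (L / D / J / G)
* which of these there is most of at the end, counted by the L in it, north-west (L / D / J / G)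
* amount of the one of these that there is most of at the end, in percent of the L charged, north
* amount of the one of these that there is most of at the end, in percent of the L charged, west
* amount of the one of these that there is most of at the end, in percent of the L charged, north-west

- I began with a ratio, the X spent per D made, because dividing the rate at which X goes by the rate at which D appears drops time out of the reckoning, which is safe once the flask has stopped by itself.
- So I first read the rate of D in the summer run: it was 0.322 h⁻¹ as a fraction of the L charged up to the first reading, then 0.109 h⁻¹ in the next interval, a fall by a factor 2.95, and 0.0333 h⁻¹ in the one after, a further fall by a factor 3.27.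
- X was never read, so I took the slowing to be X running down; the third rate was ten times smaller than the first, and summer D read 33.8% at 4.00 h and 33.7% at 8.00 h, a difference inside the scatter, so I treated the end as a stop.
- I then defined the price of D as the X charged beyond the L consumed, divided by the D at the stop, assuming X was used up; summer and dusk averaged 1.51.
- This price gave me D of 26.5% in west and 72.9% in north-west; north has less X than L, so the price alone gave me no figure there.
- The forecast named G at 71% in north, G at 71% in west and D at 71% in north-west, which is lower than my north-west figure; its own balance gave D of about 73 in north-west, and it then wrote: “A reversible G/D equilibrium would give nearer 62, so I take 71 with a wider range”.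
- The flasks gave G at 69.3% in north, G at 68.1% in west and D at 66.5% in north-west.

    L + X → G (k = 100 L mol⁻¹ h⁻¹)
    L + X → J, rate k2*[L] as long as [X] is above zero (k = 0.100 h⁻¹)
    X + G → D (k = 12.0 L mol⁻¹ h⁻¹)
    2 X → Z (k = 4.00 L mol⁻¹ h⁻¹)

West ended with D at 28.1% and L at 1.35%, a price of 1.47, the part above one being X that went to Z, 0.469 per D. The neighbour of north with 1.60 equiv of X, where the price gives D of 39.8%, held 40.7%. In north, the half-life of G by its turning into D was 1.1 h at 0.0715 h, shorter than the 8.0 h allowed. Yet X, the limiting reagent there, stood at 0% by 4.00 h, and G read 69.3% then and 69.3% at 80.0 h.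

The runs were computed on assumed constants; the scatter is artificial.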